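Readings and results are calculated with constants of no real substance, and the scatter is random.

- The easy step first: in the winter and dawn runs target creeps up while starting material falls, so I read intermediate as a resting state, a pool feeding target.

| flask | starting material | coupling partner | protic impurity | temperature | remark | time |
|---|---|---|---|---|---|---|
| winter | 0.025 M | 0.15 M | 2.5 mM | 80 °C | run made earlier |  |
| dawn | 0.10 M | 0.15 M | 2.5 mM | 98 °C | run made earlier |  |
| south | 0.050 M | 0.150 M | 2.50 mM | 110 °C |  | 5.0 h |
| north-east | 0.050 M | 0.150 M | 2.50 mM | 85 °C |  | 5.0 h |

| run | time / h | target / % | starting material / % |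
|---|---|---|---|
| winter | 0.667 | 0 | 83.1 |
| winter | 2.00 | 1.2 | 56.4 |
| winter | 4.00 | 3.5 | 33.5 |
| winter | 6.00 | 5.9 | 19.2 |
| winter | 8.00 | 8.3 | 13.2 |
| winter | 12.0 | 12.7 | 5.5 |
| dawn | 0.333 | 1.6 | 69.5 |
| dawn | 0.833 | 3.4 | 43.3 |
| dawn | 1.50 | 6.2 | 28.0 |
| dawn | 2.50 | 13.3 | 15.5 |
| dawn | 4.00 | 16.8 | 5.6 |
| dawn | 5.00 | 21.1 | 4.2 |

(standard deviation of a reading: 1 percentage point)

1. which flask leads in amount of target, in percent of the starting material charged ("all alike" within 1.5 percentage points) (south / north-east / all alike)
2. how much target is there at the end, in percent of the starting material charged: south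
3. how much target is there at the end, in percent of the starting material charged: north-east

- candidate steps: intermediate <-> isomer of the product A; coupling partner + protic impurity -> quenched reagent; starting material + coupling partner -> intermediate + by-product; target <-> isomer of the product B; intermediate <-> target

- I take the pool as reacted starting material minus target. Target's rise divided by the mean pool gives a feed rate κ: 0.0170 h⁻¹ in the winter run and 0.0664 h⁻¹ in the dawn run. The two runs differ in charge as well, but I put the whole difference down to temperature as an assumption, so ln κ climbs 0.0758 K⁻¹.
- Coupling partner stands in excess in the winter run, so starting material falls first-order there at 0.251 h⁻¹. I assume this rate climbs with temperature like κ.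
- Subtracting that lag from the time leaves h, the hours of full pool.
- My rule is θ = κh, the share of the pool turned to target, trusted as an amount while θ stays small. The first way to a number is θ itself.
- North-east: 0.0248 h⁻¹ and 2.71 h give 0.0671, so about 6.71% target.
- The second way is a clock. If everything speeds alike, north-east's end matches the winter run at 7.30 h, where the readings interpolate to 7.46%. The two agree within the scatter, but both lean on the winter readings and the same climb of ln κ, so I take this as a check of the lag reckoning and not of that climb.
- South: θ comes to 0.756, but the clock maps the dawn run's last reading, 21.1%, to 2.01 h of south and has no reading after it.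
- The ways part there, and θ is the one that cheats: the dawn run ends at 0.238, and south's θ lies far above that. I commit to south leading and read no amount from its θ.
- The forecast says south, with 40% for south and 7% for north-east: “the hotter flask speeds up the slow second step far more in absolute terms”.

    intermediate ⇌ isomer of the product A (K = 2.40, k = 0.110 h⁻¹, Ea = 123 kJ mol⁻¹, ΔH = −19.0 kJ mol⁻¹)
    coupling partner + protic impurity → quenched reagent (k = 180 M⁻¹ h⁻¹, Ea = 81.0 kJ mol⁻¹)
    starting material + coupling partner → intermediate + by-product (k = 22.0 M⁻¹ h⁻¹, Ea = 91.0 kJ mol⁻¹)
    target ⇌ isomer of the product B (K = 7.20, k = 0.350 h⁻¹, Ea = 110 kJ mol⁻¹, ΔH = −26.0 kJ mol⁻¹)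
    intermediate ⇌ target (K = 0.420, k = 0.400 h⁻¹, Ea = 112 kJ mol⁻¹, ΔH = −55.0 kJ mol⁻¹)
    (constants at 110 °C)

- The flasks give 13.7% in south and 7.96% in north-east, so south leads. South's target stood at 18.1% after 2.50 h, and at the end it is made at 0.556 of the rate it is used up. North-east's θ of 0.0671 lands within 1.2 percentage points, while south's 0.756 overshoots by 62 points.
- A neighbour of south charged with 0.037 M of coupling partner makes that partner the limiting reagent. After the protic impurity takes 2.50 mM of it, the partner can convert 69.0% of the starting material. Scaled by that share, θ is 0.522, still above the dawn run's, so I read no amount from it. The computed flask gives 9.50% target, with 35% of the starting material left.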